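**Strategy.** The ten-membered carbocycle is closed between C1 and C10 (germacrane numbering) by an intramolecular Nozaki–Hiyama–Kishi reaction. The step exploits the C1 carbinol flanked by the exocyclic C10=C14 methylene. A 2-iodoallyl unit (C9–C10(I)=C14) adds to a C1 aldehyde and gives ring, allylic alcohol and 1,1-disubstituted alkene in one operation. The precursor is a seco-aldehyde in which the cis-fused α-methylene-γ-butyrolactone (C6/C7), the ring-cis C4=C5 olefin, the C15 acetate and the C8 ester are already in place. It is assembled by an indium-mediated Barbier allylation/lactonisation of an enal (C1–C6) with a 2-(bromomethyl)enoate (C7–C14).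

Key step: step 19

Remark (numbering and reading of the target): germacrane numbering is used throughout. C1 = CHOH, C4 carries C15H2OAc, C6 = lactone carbinol, C8 = acyloxy carbon, C10 carries the C14 methylene, C11–C13 = lactone acrylate unit, primed numbers = side-chain acid. Read from the SMILES, the lactone is cis-fused (H6/H7 syn), C3 and C6 are cis on C4=C5, and the configurations are 1R, 6S, 7R, 8S, 3'R. For intermediates whose CIP descriptors change formally with the protecting group, the configuration is given as "as in the target". All starting materials are taken to be commercially available.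

**Fragment 1 (C1–C6, C15)**

Step 1
Reactants: 1 but-2-yne-1,4-diol
Product: 2 4-(tert-butyldimethylsilyloxy)but-2-yn-1-ol
Conditions: TBSCl (1 equiv), imidazole, DMF, 0 °C, 1 in excess (4 equiv)
Reagents that add atoms: tert-butyldimethylsilyl chloride, CC(C)(C)[Si](C)(C)Cl
Why: Statistical monosilylation of the symmetrical diol, made selective by the excess of diol; no stereocenter is involved.

Step 2
Reactants: 2 4-(tert-butyldimethylsilyloxy)but-2-yn-1-ol
Product: 4 (Z)-4-(tert-butyldimethylsilyloxy)-3-iodobut-2-en-1-ol, via sodium alkenylalanate 3 (not isolated)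
Conditions: NaAlH2(OCH2CH2OMe)2, THF, 0 °C to rt; then I2, −78 °C to 0 °C
Reagents that add atoms: iodine, II
Why: Hydroxyl-directed trans-hydroalumination of the propargylic alcohol places aluminium on the future C4 in a five-membered alanate, and iodinolysis with retention should give the Z-iodide (I cis to CH2OH), which fixes the later C4=C5 geometry.

Step 3
Reactants: 4 (Z)-4-(tert-butyldimethylsilyloxy)-3-iodobut-2-en-1-ol; 5 3,3-dimethoxyprop-1-ene
Product: 7 (E)-3-[(tert-butyldimethylsilyloxy)methyl]-6,6-dimethoxyhex-2-en-1-ol, via 9-(3,3-dimethoxypropyl)-9-BBN 6 (not isolated)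
Conditions: 5, 9-BBN, THF, 0 °C to rt; then 4, PdCl2(dppf) (5 mol %), AsPh3, Cs2CO3, DMF/H2O, rt
Reagents that add atoms: none
Why: B-alkyl Suzuki–Miyaura coupling: anti-Markovnikov hydroboration of the acrolein acetal, then sp3–sp2 coupling on zerovalent palladium with retention of the alkene geometry, should put the C1–C3 chain cis to the future C6.

Step 4
Reactants: 7 (E)-3-[(tert-butyldimethylsilyloxy)methyl]-6,6-dimethoxyhex-2-en-1-ol
Product: 8 (E)-3-[(tert-butyldimethylsilyloxy)methyl]-6,6-dimethoxyhex-2-enal
Conditions: TEMPO (10 mol %), PhI(OAc)2, CH2Cl2, rt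
Reagents that add atoms: none
Why: Oxoammonium (TEMPO) oxidation of the primary allylic alcohol should give the enal without E/Z isomerisation and without touching the acetal or the silyl ether.

**Fragment 2 (C7–C14)**

Step 5
Reactants: 9 methyl (S)-oxirane-2-carboxylate; 10 (1-bromovinyl)trimethylsilane
Product: 11 methyl (S)-2-hydroxy-4-(trimethylsilyl)pent-4-enoate
Conditions: 10, Mg, THF, reflux; then CuI (10 mol %), 9, THF, −40 to −20 °C
Reagents that add atoms: none
Why: Copper-catalysed Grignard opening of the glycidic ester at the unsubstituted carbon (SN2) leaves the (S)-stereocenter, the future C8, untouched; the α-silylvinyl group is a masked 2-iodoallyl unit.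

Step 6
Reactants: 11 methyl (S)-2-hydroxy-4-(trimethylsilyl)pent-4-enoate
Product: 12 methyl (S)-2-(tert-butyldimethylsilyloxy)-4-(trimethylsilyl)pent-4-enoate
Conditions: TBSCl, imidazole, DMF, rt
Reagents that add atoms: tert-butyldimethylsilyl chloride, CC(C)(C)[Si](C)(C)Cl
Why: Standard silylation of the secondary α-hydroxy ester; the bulky silyl ether is the control element for the later allylation.

Step 7
Reactants: 12 methyl (S)-2-(tert-butyldimethylsilyloxy)-4-(trimethylsilyl)pent-4-enoate
Product: 13 methyl (S)-2-(tert-butyldimethylsilyloxy)-4-iodopent-4-enoate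
Conditions: NIS, (CF3)2CHOH, 0 °C
Reagents that add atoms: N-iodosuccinimide, O=C1CCC(=O)N1I
Why: Electrophilic ipso-iododesilylation of the 1,1-disubstituted vinylsilane (β-silyl cation pathway) should give the 2-iodoalkene needed for the ring closure.

Step 8
Reactants: 13 methyl (S)-2-(tert-butyldimethylsilyloxy)-4-iodopent-4-enoate
Product: 14 (S)-2-(tert-butyldimethylsilyloxy)-4-iodopent-4-enal
Conditions: i-Bu2AlH (1.1 equiv), CH2Cl2, −78 °C
Reagents that add atoms: none
Why: Low-temperature half-reduction of an α-silyloxy ester stops at the aldehyde through a stable tetrahedral aluminium hemiacetal; the vinyl iodide is inert.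

Step 9
Reactants: 14 (S)-2-(tert-butyldimethylsilyloxy)-4-iodopent-4-enal; 15 methyl acrylate
Product: 16 methyl (4S)-4-(tert-butyldimethylsilyloxy)-3-hydroxy-6-iodo-2-methylidenehept-6-enoate (C3 epimer mixture)
Conditions: DABCO (0.5 equiv), 15 (excess, neat), rt
Reagents that add atoms: none
Why: Morita–Baylis–Hillman reaction of an activated α-silyloxy aldehyde; the new carbinol center becomes sp2 in the next step, so the epimer mixture is used as such.

Step 10
Reactants: 16 methyl (4S)-4-(tert-butyldimethylsilyloxy)-3-hydroxy-6-iodo-2-methylidenehept-6-enoate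
Product: 17 methyl (2Z,4S)-2-(bromomethyl)-4-(tert-butyldimethylsilyloxy)-6-iodohepta-2,6-dienoate
Conditions: NBS, Me2S, CH2Cl2, 0 °C to rt
Reagents that add atoms: N-bromosuccinimide, O=C1CCC(=O)N1Br
Why: Activation of the allylic alcohol as an alkoxysulfonium salt and SN2' delivery of bromide transposes the allyl system to the thermodynamically preferred Z-2-(bromomethyl)enoate (C8 cis to CH2Br).

**Fragment 3 (side-chain acid)**

Step 11
Reactants: 18 (R)-2-(2,2-dimethyl-1,3-dioxolan-4-yl)ethan-1-ol
Product: 19 (R)-2-(2,2-dimethyl-1,3-dioxolan-4-yl)acetaldehyde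
Conditions: TEMPO (10 mol %), PhI(OAc)2, CH2Cl2, rt
Reagents that add atoms: none
Why: Oxoammonium oxidation of the primary alcohol to the aldehyde under non-aqueous conditions that spare the acetonide; the stereocenter is not α to the carbonyl.

Step 12
Reactants: 19 (R)-2-(2,2-dimethyl-1,3-dioxolan-4-yl)acetaldehyde
Product: 20 (R)-2-(2,2-dimethyl-1,3-dioxolan-4-yl)prop-2-enal
Conditions: aq. CH2O (37 %), pyrrolidine (10 mol %), propionic acid (10 mol %), i-PrOH, 45 °C
Reagents that add atoms: formaldehyde, C=O
Why: Amine-catalysed Mannich condensation and elimination (organocatalytic α-methylenation of an aldehyde) installs the exo-methylene next to the untouched C3' stereocenter.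

Step 13
Reactants: 20 (R)-2-(2,2-dimethyl-1,3-dioxolan-4-yl)prop-2-enal
Product: 21 (R)-2-(2,2-dimethyl-1,3-dioxolan-4-yl)prop-2-enoic acid
Conditions: NaClO2, NaH2PO4, 2-methylbut-2-ene, t-BuOH/H2O, 0 °C to rt
Reagents that add atoms: sodium chlorite, [Na+].[O-]Cl=O
Why: Pinnick oxidation converts the 2-substituted acrolein into the acrylic acid without touching the alkene or, at this buffered pH, the acetonide.

**Union and endgame**

Step 14
Reactants: 8 (E)-3-[(tert-butyldimethylsilyloxy)methyl]-6,6-dimethoxyhex-2-enal; 17 methyl (2Z,4S)-2-(bromomethyl)-4-(tert-butyldimethylsilyloxy)-6-iodohepta-2,6-dienoate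
Product: 23 cis-fused α-methylene lactone bis-TBS ether, via syn-hydroxy ester 22 (not isolated)
Conditions: In powder, DMF, rt; then PPTS (cat.), toluene, 60 °C
Reagents that add atoms: none
Why: Indium-mediated Barbier allylation with lactonisation: the Z-allylindium should add through a chair transition state to give the C6/C7 syn adduct, the aldehyde approaching the C7 face anti to the C8 silyloxy group in the conformer that minimises 1,3-allylic strain (C8–H eclipsing C7=C11), and acid-catalysed ring closure then gives the cis-fused lactone with C6, C7 and C8 as in the target.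

Step 15
Reactants: 23 cis-fused α-methylene lactone bis-TBS ether
Product: 24 C8,C15-diol lactone
Conditions: HF·pyridine, pyridine, THF, 0 °C to rt
Reagents that add atoms: none
Why: Buffered fluoride cleavage of both silyl ethers under weakly acidic, non-aqueous conditions that should leave the dimethyl acetal, the vinyl iodide and the lactone intact and avoid base-induced translactonisation to O8.

Step 16
Reactants: 24 C8,C15-diol lactone
Product: 25 C15 acetate C8 alcohol
Conditions: AcCl (1.1 equiv), 2,4,6-collidine, CH2Cl2, −78 °C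
Reagents that add atoms: acetyl chloride, CC(=O)Cl
Why: Kinetically selective acetylation of the primary allylic C15 hydroxyl over the hindered secondary C8 hydroxyl with a weak hindered base at low temperature.

Step 17
Reactants: 25 C15 acetate C8 alcohol; 21 (R)-2-(2,2-dimethyl-1,3-dioxolan-4-yl)prop-2-enoic acid
Product: 27 C8 ester acetal, via mixed trichlorobenzoic anhydride 26 (not isolated)
Conditions: 21, 2,4,6-trichlorobenzoyl chloride, Et3N, toluene, rt; then 25, DMAP, rt
Reagents that add atoms: none
Why: Yamaguchi esterification acylates the hindered C8 alcohol through the acylpyridinium ion of the mixed anhydride, with retention at C8 and C3'.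

Step 18
Reactants: 27 C8 ester acetal
Product: 29 seco-aldehyde, via C1 methoxy collidinium triflate 28 (not isolated)
Conditions: TESOTf, 2,4,6-collidine, CH2Cl2, 0 °C; then H2O
Reagents that add atoms: water, O
Why: Silyl triflate/collidine activation converts the unhindered aldehyde-derived dimethyl acetal into a collidinium salt that water hydrolyses to the aldehyde, a pathway that the more hindered acetone ketal of the side chain should not follow.

Step 19
Reactants: 29 seco-aldehyde
Product: 30 macrocyclic C1 alcohol acetonide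
Conditions: CrCl2 (10 equiv), NiCl2 (0.1 equiv), DMSO/THF, rt, 2 mM, slow addition of 29
Reagents that add atoms: none
Why: Zerovalent nickel, formed from NiCl2 and CrCl2, inserts into the C10–I bond, transmetalation gives an alkenylchromium species of trivalent chromium, and this adds to the C1 aldehyde to form the C1–C10 bond and the chromium alkoxide of the allylic alcohol. The closest known reaction type is the intramolecular Nozaki–Hiyama–Kishi cyclisation of 2-iodoalk-1-enyl aldehydes, which is established for medium rings that carry an exocyclic methylene next to the new carbinol. The ten-membered carbocycle is closed in a 10-exo-trig mode (attack on the C1 carbonyl carbon, oxygen outside the ring, C10=C14 left exocyclic). The new C1 stereocenter is under substrate control: the cis-fused lactone and the ring-cis C4=C5 olefin fold the chain, and addition is expected on the aldehyde face that places the chromium alkoxide outside the forming ring and on the side away from the C8 ester, which corresponds to 1R. The step needs chemoselectivity for the aldehyde over the two enoates, the lactone and the allylic acetate, secured by the aldehyde selectivity of organochromium reagents and the absence of phosphine ligands on nickel, and it needs ring closure over oligomerisation, secured by high dilution and the preorganised chain.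

Step 20
Reactants: 30 macrocyclic C1 alcohol acetonide
Product: 31 CNP0245550.1
Conditions: AcOH/H2O (4:1), 40 °C
Reagents that add atoms: none
Why: Mild acid hydrolysis of the terminal isopropylidene ketal frees the 3',4'-diol, under conditions that the allylic acetate, both enoates and the C1 allylic alcohol should tolerate.

**Compound list**

1 | but-2-yne-1,4-diol | OCC#CCO | starting material
2 | 4-(tert-butyldimethylsilyloxy)but-2-yn-1-ol | OCC#CCO[Si](C)(C)C(C)(C)C | intermediate
3 | sodium alkenylalanate: five-membered ring in which Al is bound to the alkoxide O and to the alkene carbon that carries CH2OTBS, with two 2-methoxyethoxy ligands on Al | [Na+].COCCO[Al-]1(OCCOC)OCC=C1CO[Si](C)(C)C(C)(C)C | intermediate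
4 | (Z)-4-(tert-butyldimethylsilyloxy)-3-iodobut-2-en-1-ol (I cis to CH2OH) | OC/C=C(I)/CO[Si](C)(C)C(C)(C)C | intermediate
5 | 3,3-dimethoxyprop-1-ene | C=CC(OC)OC | starting material
6 | 9-(3,3-dimethoxypropyl)-9-borabicyclo[3.3.1]nonane | COC(OC)CCB1C2CCCC1CCC2 | intermediate
7 | (E)-3-[(tert-butyldimethylsilyloxy)methyl]-6,6-dimethoxyhex-2-en-1-ol (CH2OH cis to the dimethoxypropyl chain) | OC/C=C(CCC(OC)OC)/CO[Si](C)(C)C(C)(C)C | intermediate
8 | (E)-3-[(tert-butyldimethylsilyloxy)methyl]-6,6-dimethoxyhex-2-enal (CHO = C6, cis to the C3–C1 chain) | O=C/C=C(CCC(OC)OC)/CO[Si](C)(C)C(C)(C)C | intermediate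
9 | methyl (S)-oxirane-2-carboxylate | COC(=O)[C@@H]1CO1 | starting material
10 | (1-bromovinyl)trimethylsilane | C=C(Br)[Si](C)(C)C | starting material
11 | methyl (S)-2-hydroxy-4-(trimethylsilyl)pent-4-enoate | COC(=O)[C@@H](O)CC(=C)[Si](C)(C)C | intermediate
12 | methyl (S)-2-(tert-butyldimethylsilyloxy)-4-(trimethylsilyl)pent-4-enoate | COC(=O)[C@@H](O[Si](C)(C)C(C)(C)C)CC(=C)[Si](C)(C)C | intermediate
13 | methyl (S)-2-(tert-butyldimethylsilyloxy)-4-iodopent-4-enoate | COC(=O)[C@@H](O[Si](C)(C)C(C)(C)C)CC(I)=C | intermediate
14 | (S)-2-(tert-butyldimethylsilyloxy)-4-iodopent-4-enal | O=C[C@@H](O[Si](C)(C)C(C)(C)C)CC(I)=C | intermediate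
15 | methyl acrylate | C=CC(=O)OC | starting material
16 | methyl (4S)-4-(tert-butyldimethylsilyloxy)-3-hydroxy-6-iodo-2-methylidenehept-6-enoate, both C3 epimers | COC(=O)C(=C)C(O)[C@@H](O[Si](C)(C)C(C)(C)C)CC(I)=C | intermediate
17 | methyl (2Z,4S)-2-(bromomethyl)-4-(tert-butyldimethylsilyloxy)-6-iodohepta-2,6-dienoate (ester trans to C4) | COC(=O)/C(CBr)=C/[C@@H](O[Si](C)(C)C(C)(C)C)CC(I)=C | intermediate
18 | (R)-2-(2,2-dimethyl-1,3-dioxolan-4-yl)ethan-1-ol | OCC[C@@H]1COC(C)(C)O1 | starting material
19 | (R)-2-(2,2-dimethyl-1,3-dioxolan-4-yl)acetaldehyde | O=CC[C@@H]1COC(C)(C)O1 | intermediate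
20 | (R)-2-(2,2-dimethyl-1,3-dioxolan-4-yl)prop-2-enal | O=CC(=C)[C@@H]1COC(C)(C)O1 | intermediate
21 | (R)-2-(2,2-dimethyl-1,3-dioxolan-4-yl)prop-2-enoic acid | OC(=O)C(=C)[C@@H]1COC(C)(C)O1 | intermediate
22 | open-chain Barbier adduct: methyl 2-methylidene ester whose C7 carries the C6 carbinol (free OH, attached to the E-configured C5=C4(CH2OTBS)CH2CH2CH(OMe)2 unit) and the (S)-C8 silyloxy carbon with the 2-iodoallyl group; C6/C7 syn, C6–C8 as in the target | COC(=O)C(=C)[C@@H]([C@@H](O)/C=C(/CO[Si](C)(C)C(C)(C)C)CCC(OC)OC)[C@@H](O[Si](C)(C)C(C)(C)C)CC(I)=C | intermediate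
23 | cis-4,5-disubstituted 3-methylideneoxolan-2-one: C5 (= C6) carries the (E)-2-[(tert-butyldimethylsilyloxy)methyl]-5,5-dimethoxypent-1-enyl group, C4 (= C7) the (1S)-1-(tert-butyldimethylsilyloxy)-3-iodobut-3-enyl group; C6, C7, C8 as in the target | C=C1C(=O)O[C@@H](/C=C(/CO[Si](C)(C)C(C)(C)C)CCC(OC)OC)[C@H]1[C@@H](O[Si](C)(C)C(C)(C)C)CC(I)=C | intermediate
24 | the same cis-lactone with free C15 and C8 hydroxyls: (E)-2-(hydroxymethyl)-5,5-dimethoxypent-1-enyl and (1S)-1-hydroxy-3-iodobut-3-enyl substituents | C=C1C(=O)O[C@@H](/C=C(/CO)CCC(OC)OC)[C@H]1[C@@H](O)CC(I)=C | intermediate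
25 | the same cis-lactone with C15 acetate and free C8 hydroxyl | C=C1C(=O)O[C@@H](/C=C(/COC(C)=O)CCC(OC)OC)[C@H]1[C@@H](O)CC(I)=C | intermediate
26 | (R)-2-(2,2-dimethyl-1,3-dioxolan-4-yl)prop-2-enoic 2,4,6-trichlorobenzoic anhydride | C=C(C(=O)OC(=O)c1c(Cl)cc(Cl)cc1Cl)[C@@H]1COC(C)(C)O1 | intermediate
27 | cis-lactone with C15 acetate, C1 dimethyl acetal, C10 vinyl iodide and C8 esterified by the (R)-acetonide acrylic acid | C=C1C(=O)O[C@@H](/C=C(/COC(C)=O)CCC(OC)OC)[C@H]1[C@@H](OC(=O)C(=C)[C@@H]2COC(C)(C)O2)CC(I)=C | intermediate
28 | as 27, but C1 carries one methoxy group and an N-bound 2,4,6-trimethylpyridinium ring (triflate salt, both C1 epimers) | C=C1C(=O)O[C@@H](/C=C(/COC(C)=O)CCC(OC)[n+]2c(C)cc(C)cc2C)[C@H]1[C@@H](OC(=O)C(=C)[C@@H]2COC(C)(C)O2)CC(I)=C.[O-]S(=O)(=O)C(F)(F)F | intermediate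
29 | seco-aldehyde: as 27 with C1 as free aldehyde (C1 aldehyde and C10 vinyl iodide on the cis-lactone core) | C=C1C(=O)O[C@@H](/C=C(/COC(C)=O)CCC=O)[C@H]1[C@@H](OC(=O)C(=C)[C@@H]2COC(C)(C)O2)CC(I)=C | intermediate
30 | 3',4'-O-isopropylidene derivative of the target: ten-membered ring closed, (1R)-hydroxyl, C10 exo-methylene | C=C1C(=O)O[C@H]2/C=C(/COC(C)=O)CC[C@@H](O)C(=C)C[C@H](OC(=O)C(=C)[C@@H]3COC(C)(C)O3)[C@@H]12 | intermediate
31 | CNP0245550.1: (1R,6S,7R,8S)-15-acetoxy-1-hydroxy-8-[(3R)-3,4-dihydroxy-2-methylidenebutanoyloxy]germacra-4,10(14),11(13)-trien-6,12-olide, cis-fused lactone, C3/C6 cis on C4=C5 | C=C1C(=O)O[C@H]2/C=C(/COC(C)=O)CC[C@@H](O)C(=C)C[C@H](OC(=O)C(=C)[C@@H](O)CO)[C@@H]12 | target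

**Count.** Total: 20 steps. Longest linear sequence: 13 steps (steps 5–10, then 14–20).

**Steps most likely to fail and fallbacks**

1. Step 19 (ring closure). The closure may show poor facial selectivity at the C1 carbonyl, so that the C1 epimer is formed preferentially; intermolecular coupling also competes. The fallback sets out from 29 and comes back at 30. The Ni/Cr closure is run as planned and gives the C1-epimeric macrocyclic alcohol F1, alone or mixed with 30. This material is oxidised with Dess–Martin periodinane (CH2Cl2, NaHCO3) to the cross-conjugated macrocyclic C1 enone F2. F2 is reduced with catecholborane and (S)-2-methyl-CBS-oxazaborolidine at −78 °C. With the alkenyl carbon C10 as the large group, this should deliver the (1R)-alcohol 30 under reagent control in place of substrate control.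

2. Step 14 (fragment union). Facial discrimination of the allylindium reagent toward the enal relative to the C8 silyloxy centre may be insufficient, because the transition state is loose and part of the Z geometry can be lost by metallotropic shift. The fallback sets out from 16 and comes back at 22. Acetylation (Ac2O, DMAP, pyridine) gives the allylic acetate F3. CuCl-catalysed SN2' borylation (B2pin2, LiCl, KOAc, DMF, rt) gives the 2-(methoxycarbonyl)allyl pinacolboronate F4, with the same alkene geometry as 17 (CH2B cis to C8). Thermal allylboration of enal 8 (toluene, 80 °C) runs through a closed six-membered chair transition state, in which 1,3-allylic strain control by the C8 centre is known to be high for this alkene geometry, and gives the O-boryl syn adduct F5. Aqueous work-up gives hydroxy ester 22, which is lactonised as in step 14.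

3. Step 18 (unmasking of C1). The side-chain acetonide may be lost in part, or take up silyl, during activation of the acetal. The fallback sets out from 25 and comes back at 29. The dimethyl acetal is hydrolysed before the acid-labile side chain is present (oxalic acid on wet silica gel, CH2Cl2, rt) to give the C8-hydroxy C1-aldehyde lactone F6. Yamaguchi esterification of F6 with acid 21 through anhydride 26 (Et3N, DMAP, toluene, rt) then gives seco-aldehyde 29 directly.

Further compounds
F1 | step 19 | C1 epimer of 30 ((1S)-alcohol) | C=C1C(=O)O[C@H]2/C=C(/COC(C)=O)CC[C@H](O)C(=C)C[C@H](OC(=O)C(=C)[C@@H]3COC(C)(C)O3)[C@@H]12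
F2 | step 19 | macrocyclic C1 ketone (1-oxo-10(14)-ene enone) with acetonide side chain | C=C1C(=O)O[C@H]2/C=C(/COC(C)=O)CCC(=O)C(=C)C[C@H](OC(=O)C(=C)[C@@H]3COC(C)(C)O3)[C@@H]12
F3 | step 14 | methyl (4S)-3-acetoxy-4-(tert-butyldimethylsilyloxy)-6-iodo-2-methylidenehept-6-enoate (C3 epimers) | COC(=O)C(=C)C(OC(C)=O)[C@@H](O[Si](C)(C)C(C)(C)C)CC(I)=C
F4 | step 14 | methyl (4S)-4-(tert-butyldimethylsilyloxy)-6-iodo-2-[(4,4,5,5-tetramethyl-1,3,2-dioxaborolan-2-yl)methyl]hepta-2,6-dienoate, ester trans to C4 | COC(=O)/C(CB1OC(C)(C)C(C)(C)O1)=C/[C@@H](O[Si](C)(C)C(C)(C)C)CC(I)=C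
F5 | step 14 | O-(pinacolboryl) derivative of hydroxy ester 22 | COC(=O)C(=C)[C@@H]([C@@H](OB1OC(C)(C)C(C)(C)O1)/C=C(/CO[Si](C)(C)C(C)(C)C)CCC(OC)OC)[C@@H](O[Si](C)(C)C(C)(C)C)CC(I)=C
F6 | step 18 | cis-lactone with C15 acetate, free C8 hydroxyl and free C1 aldehyde | C=C1C(=O)O[C@@H](/C=C(/COC(C)=O)CCC=O)[C@H]1[C@@H](O)CC(I)=C
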